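**Strategy**

The benzo ring is disconnected at C5–C6, back to a pyrrole that carries a vinyl group on C3 and a diazoacetyl group on C2. Light converts the diazoketone into a ketene whose central carbon (future C6) closes onto the vinyl terminus (future C5). This single operation forms C5–C6, closes the six-membered carbocycle and leaves a free hydroxyl on C6. The feature exploited is the oxygen-bearing C6 of the benzenoid ring lying between the brominated C5 and C7: the phenol directs both bromines ortho, its para position being the ring-fusion carbon C3a. O-Methylation, loss of the N-sulfonyl group and bromination of C3 of the free indole finish the synthesis.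

Key step: step 6

Remark: the target is a planar aromatic compound without any stereocentre, so there is no enantiomer to control and no stereodescriptor appears. Ts = p-toluenesulfonyl.

**Route**

Step 1
Reactants: 1 3-bromo-1H-pyrrole-2-carbaldehyde; 2 p-toluenesulfonyl chloride
Product: 3 3-bromo-1-tosyl-1H-pyrrole-2-carbaldehyde
Conditions: NaH, THF, 0 °C; then TsCl, 0 °C to rt
Reagents that add atoms: none
Why: The N–H of a 2-formylpyrrole is acidic enough for clean deprotonation, and the sodium salt should be sulfonylated on nitrogen (N-sulfonylation of an azole), giving the electron-poor pyrrole needed later.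

Step 2
Reactants: 3 3-bromo-1-tosyl-1H-pyrrole-2-carbaldehyde; 4 potassium vinyltrifluoroborate
Product: 5 1-tosyl-3-vinyl-1H-pyrrole-2-carbaldehyde
Conditions: PdCl2(dppf)·CH2Cl2 (cat.), Et3N, n-PrOH, 90 °C, degassed
Reagents that add atoms: none
Why: Suzuki–Miyaura vinylation should proceed because the C3–Br bond next to the formyl group on an N-sulfonyl pyrrole is activated for oxidative addition, while the amine/alcohol medium is too weakly basic to strip the sulfonyl group.

Step 3
Reactants: 5 1-tosyl-3-vinyl-1H-pyrrole-2-carbaldehyde
Product: 6 1-tosyl-3-vinyl-1H-pyrrole-2-carboxylic acid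
Conditions: NaClO2, NaH2PO4, 2-methyl-2-butene (excess), t-BuOH/THF/H2O, 0 °C to rt
Reagents that add atoms: sodium chlorite, [Na+].[O-]Cl=O
Why: Pinnick oxidation unveils the acid under buffered, mildly acidic conditions that spare the N-sulfonyl group (saponification of an ester here would remove it first), and the scavenger alkene takes up HOCl before it can reach the vinyl group.

Step 4
Reactants: 6 1-tosyl-3-vinyl-1H-pyrrole-2-carboxylic acid
Product: 7 1-tosyl-3-vinyl-1H-pyrrole-2-carbonyl chloride
Conditions: (COCl)2, DMF (cat.), CH2Cl2, 0 °C to rt; volatiles removed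
Reagents that add atoms: oxalyl chloride, O=C(Cl)C(=O)Cl
Why: Vilsmeier-type activation should convert the hindered acid into its chloride at or below room temperature, and the vinyl group, deactivated by the acyl and sulfonyl groups on the ring, should tolerate the HCl released.

Step 5
Reactants: 7 1-tosyl-3-vinyl-1H-pyrrole-2-carbonyl chloride
Product: 8 2-diazo-1-(1-tosyl-3-vinyl-1H-pyrrol-2-yl)ethan-1-one
Conditions: CH2N2 (excess, ethereal, from Diazald), Et2O/CH2Cl2, 0 °C, dark
Reagents that add atoms: diazomethane, C=[N+]=[N-]
Why: Acylation of diazomethane (first stage of the Arndt–Eistert sequence) should work because the small nucleophile reaches the flanked acid chloride and a second equivalent removes HCl as chloromethane, so no chloromethyl ketone forms.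

Step 6
Reactants: 8 2-diazo-1-(1-tosyl-3-vinyl-1H-pyrrol-2-yl)ethan-1-one
Product: 11 1-tosyl-1H-indol-6-ol, via pyrrol-2-ylketene 9 (not isolated), via 1,5-dihydroindol-6-one 10 (not isolated)
Conditions: hν (365 nm), degassed dry ClCH2CH2Cl (0.01 M), 20 °C; then 60 °C in the dark
Reagents that add atoms: none
Why: Excitation of the diazoketone expels N2 and the pyrrol-2-yl group migrates from the carbonyl carbon to the former diazo carbon (photochemical Wolff rearrangement), giving ketene 9 in which the CH carbon is the future C7 and the ketene carbon the future C6. In 9 the ketene C=C, the pyrrole C2=C3 bond and the vinyl group form a hexatriene held cis on adjacent ring carbons, which should close by thermal disrotatory 6π electrocyclisation, the ketene carbon bonding to the vinyl CH2 to form C5–C6 and the six-membered carbocycle as dienone 10, which enolises to phenol 11. The closest known reaction type is the photo-Wolff/dienylketene electrocyclisation used for aromatic annulation of aryl and heteroaryl diazoketones to phenols. No stereocentre is created. The selectivity needed is ring closure over capture of the ketene by water or by the phenol formed and over carbene pathways such as addition to the vinyl group; it is secured by the enforced proximity of ketene and vinyl group, the reduced aromatic stabilisation of the N-sulfonyl pyrrole, high dilution in a dry non-nucleophilic solvent and light that the product should not absorb. Placing the acyl group on pyrrole C2 and the vinyl group on C3 fixes the oxygen at C6.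

Step 7
Reactants: 11 1-tosyl-1H-indol-6-ol
Product: 12 5,7-dibromo-1-tosyl-1H-indol-6-ol
Conditions: NBS (2.05 equiv), i-Pr2NH (cat.), CH2Cl2, 0 °C to rt
Reagents that add atoms: N-bromosuccinimide, O=C1CCC(=O)N1Br
Why: Phenol-directed electrophilic bromination (amine-catalysed ortho-bromination with NBS) should hit C5 and C7, the two positions ortho to the C6 hydroxyl, because the para position is the ring-fusion carbon C3a and the N-sulfonyl group keeps C2/C3 far less reactive than the phenol ring.

Step 8
Reactants: 12 5,7-dibromo-1-tosyl-1H-indol-6-ol
Product: 13 5,7-dibromo-6-methoxy-1-tosyl-1H-indole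
Conditions: MeI, K2CO3, DMF, rt
Reagents that add atoms: iodomethane, CI
Why: Williamson O-methylation should be clean because the 2,6-dibromophenol is acidic and its phenoxide is readily methylated, while the sulfonyl group still masks nitrogen and so excludes N-methylation.

Step 9
Reactants: 13 5,7-dibromo-6-methoxy-1-tosyl-1H-indole
Product: 14 5,7-dibromo-6-methoxy-1H-indole
Conditions: KOH, THF/MeOH/H2O, 60 °C
Reagents that add atoms: none
Why: Nucleophilic cleavage of the N-sulfonyl indole at sulfur should release the indolide, a good leaving group made better by the peri C7 bromine, while the unactivated aryl bromides and the methyl ether are inert to aqueous-alcoholic base.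

Step 10
Reactants: 14 5,7-dibromo-6-methoxy-1H-indole
Product: 15 3,5,7-tribromo-6-methoxy-1H-indole
Conditions: NBS (1.0 equiv), DMF, −20 to 0 °C, dark
Reagents that add atoms: N-bromosuccinimide, O=C1CCC(=O)N1Br
Why: Electrophilic bromination of a free (N–H) indole should occur at the enamine-like C3 much faster than at C2 or at C4 (meta to the methoxy group and next to bromine), so one equivalent of NBS at low temperature should give the 3-bromo compound.

**Compound list**

1 | 3-bromo-1H-pyrrole-2-carbaldehyde | O=Cc1[nH]ccc1Br | starting material
2 | p-toluenesulfonyl chloride | Cc1ccc(S(=O)(=O)Cl)cc1 | starting material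
3 | 3-bromo-1-tosyl-1H-pyrrole-2-carbaldehyde | O=Cc1c(Br)ccn1S(=O)(=O)c1ccc(C)cc1 | intermediate
4 | potassium vinyltrifluoroborate | C=C[B-](F)(F)F.[K+] | starting material
5 | 1-tosyl-3-vinyl-1H-pyrrole-2-carbaldehyde | O=Cc1c(C=C)ccn1S(=O)(=O)c1ccc(C)cc1 | intermediate
6 | 1-tosyl-3-vinyl-1H-pyrrole-2-carboxylic acid | O=C(O)c1c(C=C)ccn1S(=O)(=O)c1ccc(C)cc1 | intermediate
7 | 1-tosyl-3-vinyl-1H-pyrrole-2-carbonyl chloride | O=C(Cl)c1c(C=C)ccn1S(=O)(=O)c1ccc(C)cc1 | intermediate
8 | 2-diazo-1-(1-tosyl-3-vinyl-1H-pyrrol-2-yl)ethan-1-one | O=C(C=[N+]=[N-])c1c(C=C)ccn1S(=O)(=O)c1ccc(C)cc1 | intermediate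
9 | 2-(1-tosyl-3-vinyl-1H-pyrrol-2-yl)ethen-1-one (pyrrol-2-ylketene) | O=C=Cc1c(C=C)ccn1S(=O)(=O)c1ccc(C)cc1 | intermediate
10 | 1-tosyl-1,5-dihydro-6H-indol-6-one | O=C1CC=C2C=CN(S(=O)(=O)c3ccc(C)cc3)C2=C1 | intermediate
11 | 1-tosyl-1H-indol-6-ol | Cc1ccc(S(=O)(=O)n2ccc3ccc(O)cc32)cc1 | intermediate
12 | 5,7-dibromo-1-tosyl-1H-indol-6-ol | Cc1ccc(S(=O)(=O)n2ccc3cc(Br)c(O)c(Br)c32)cc1 | intermediate
13 | 5,7-dibromo-6-methoxy-1-tosyl-1H-indole | COc1c(Br)cc2ccn(S(=O)(=O)c3ccc(C)cc3)c2c1Br | intermediate
14 | 5,7-dibromo-6-methoxy-1H-indole | COc1c(Br)cc2cc[nH]c2c1Br | intermediate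
15 | 3,5,7-tribromo-6-methoxy-1H-indole | COc1c(Br)cc2c(Br)c[nH]c2c1Br | target

**Step count and risk**

Total step count: 10. Longest linear sequence: 10 steps (from 1).

Steps most likely to fail:

Step 6. The excited diazoketone may leak into carbene chemistry (addition to the neighbouring vinyl group) instead of rearranging, or the ketene may be captured by the phenol as it forms instead of cyclising. The fallback sets out from 8 and comes back at 11. The diazoketone is rearranged without light by silver(I) benzoate and Et3N in aqueous THF, so that the ketene is hydrated and the Arndt–Eistert homologation is completed to 2-(1-tosyl-3-vinyl-1H-pyrrol-2-yl)acetic acid F1; any 11 formed directly is simply collected. Heating F1 in acetic anhydride with potassium acetate should regenerate the same dienylketene from the mixed anhydride in a medium whose only nucleophile is acetate (Stobbe-type benzannulation conditions). Ring closure is then followed by acetylation in the flask to 1-tosyl-1H-indol-6-yl acetate F2, which protects the phenol from the ketene. Brief methanolysis (K2CO3, MeOH, 0 °C) removes the acetate and should give 11.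

Step 7. The second bromination, at C7 in the peri position to the N-sulfonyl group, may lag, so that bromine spills onto C3 of the pyrrole ring and mixtures result. The fallback sets out from 11 and comes back at 15. Because C3 must carry bromine in the target anyway, the substitution is driven to completion with excess Br2 in AcOH/NaOAc (N-sulfonylindoles take bromine at C3) to give 3,5,7-tribromo-1-tosyl-1H-indol-6-ol F3. O-Methylation (MeI, K2CO3, DMF) gives 3,5,7-tribromo-6-methoxy-1-tosyl-1H-indole F4, and hydroxide cleavage of the sulfonamide (KOH, THF/MeOH/H2O) should deliver 15 directly, bypassing 12 to 14.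

Step 2. The sulfonyl group may be lost from the activated 2-formylpyrrole during the coupling, or the vinyl product may be consumed by Heck-type oligomerisation with unreacted bromide. The fallback sets out from 1 and comes back at 5, with the order of events reversed. The unprotected bromoaldehyde 1 is coupled with 4 under aqueous carbonate conditions (PdCl2(dppf), Cs2CO3, THF/H2O, 80 °C), where there is no sulfonyl group to lose, to give 3-vinyl-1H-pyrrole-2-carbaldehyde F5. N-Sulfonylation of F5 with 2 (NaH, THF, 0 °C) then gives 5.

Further compounds
F1 | step 6 | 2-(1-tosyl-3-vinyl-1H-pyrrol-2-yl)acetic acid | O=C(O)Cc1c(C=C)ccn1S(=O)(=O)c1ccc(C)cc1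
F2 | step 6 | 1-tosyl-1H-indol-6-yl acetate | CC(=O)Oc1ccc2ccn(S(=O)(=O)c3ccc(C)cc3)c2c1
F3 | step 7 | 3,5,7-tribromo-1-tosyl-1H-indol-6-ol | Cc1ccc(S(=O)(=O)n2cc(Br)c3cc(Br)c(O)c(Br)c32)cc1
F4 | step 7 | 3,5,7-tribromo-6-methoxy-1-tosyl-1H-indole | COc1c(Br)cc2c(Br)cn(S(=O)(=O)c3ccc(C)cc3)c2c1Br
F5 | step 2 | 3-vinyl-1H-pyrrole-2-carbaldehyde | O=Cc1[nH]ccc1C=C
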